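**Retrosynthetic overview**

1. Both benzoates go on last, onto C7–O and C4–O of diol 17. The C2=C3 bond comes from the C2 ketone of cyclohexanone 12 through its enol triflate and a palladium/formate reduction.
2. The six-membered carbocycle is the only ring of the target. It is closed by the intramolecular aldol addition C3→C4 of methyl ketone aldehyde 10; the acetonide is only a protecting ring.
3. Aldehyde 10 comes from the branched lactone 4 by Weinreb amide opening, MeMgBr (brings C3) and periodate cleavage of the mannose C5–C6 bond (frees the C4 aldehyde).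
4. The quaternary C1 is set first, by the crossed aldol of diacetone-D-mannose with formaldehyde (brings C7). C6 and C5 are mannose C3 and C4.
5. Feature: in the carbocycle, C1 is a fully substituted carbinol carbon (OH, C7H2O) between C6–OH and the C2=C3 bond. The chain C2–C1–C6–C5–C4 therefore maps onto C1–C5 of a 2-C-hydroxymethyl-D-lyxose cut from D-mannose, and a C2 ketone can enolise only toward C3, which fixes the alkene position.

Key step: step 7

Remarks on the chemistry:
- Ring numbering throughout: C1 = carbinol carbon bearing C7H2O, C2=C3, C4 (OBz), C5 (OH), C6 (OH). In this numbering the target is (1S,4R,5S,6S).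
- C1 is not made by adding an acetyl anion equivalent to an acyclic α,β-dialkoxy ketone, because attack on the α-chelate would put the tertiary oxygen on the wrong face. The cis-fused furanose acetonide fixes this centre instead.
- Assumption: lactol 3 is used as its anomeric mixture; the anomeric centre is removed in step 2.

**Route**

Step 1
Reactants: 1 2,3:5,6-di-O-isopropylidene-α-D-mannofuranose; 2 formaldehyde
Product: 3 2-C-(hydroxymethyl)-2,3:5,6-di-O-isopropylidene-D-mannofuranose (anomeric mixture)
Conditions: 37% aq. HCHO, K2CO3, MeOH, 65 °C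
Reagents that add atoms: formaldehyde (2), C=O
Why: Base-mediated crossed aldol of the ring-opened aldehyde with formaldehyde, in which the electrophile adds to C2 of the dioxolane enolate on the face opposite the C4 chain, so that C7H2OH replaces H-2, the 2,3-acetonide stays cis-fused and the furanose re-closes, which sets the quaternary carbon (target C1).

Step 2
Reactants: 3 2-C-(hydroxymethyl)-2,3:5,6-di-O-isopropylidene-D-mannofuranose
Product: 4 2-C-(hydroxymethyl)-2,3:5,6-di-O-isopropylidene-D-mannono-1,4-lactone
Conditions: Br2, BaCO3, H2O/1,4-dioxane, rt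
Reagents that add atoms: none
Why: Bromine (hypobromite) oxidation of an aldose lactol to the 1,4-lactone is selective for the hemiacetal C–H, and the carbonate buffer protects the acetonides while the primary alcohol is left alone.

Step 3
Reactants: 4 2-C-(hydroxymethyl)-2,3:5,6-di-O-isopropylidene-D-mannono-1,4-lactone
Product: 5 2-C-(hydroxymethyl)-2,3:5,6-di-O-isopropylidene-N-methoxy-N-methyl-D-mannonamide
Conditions: MeNH(OMe)·HCl, AlMe3, CH2Cl2, 0 °C to rt; used crude
Reagents that add atoms: N,O-dimethylhydroxylamine hydrochloride, CNOC.Cl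
Why: Weinreb aminolysis of a lactone by the aluminium amide opens the ring without touching a stereocentre and sets free O-4 (target C5–O) as a hydroxyl that can now be protected on its own.

Step 4
Reactants: 5 2-C-(hydroxymethyl)-2,3:5,6-di-O-isopropylidene-N-methoxy-N-methyl-D-mannonamide
Product: 6 4-O-(tert-butyldimethylsilyl)-2-C-[(tert-butyldimethylsilyloxy)methyl]-2,3:5,6-di-O-isopropylidene-N-methoxy-N-methyl-D-mannonamide
Conditions: TBSOTf, 2,6-lutidine, CH2Cl2, 0 °C
Reagents that add atoms: tert-butyldimethylsilyl triflate, CC(C)(C)[Si](C)(C)OS(=O)(=O)C(F)(F)F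
Why: Silyl ether formation with a silyl triflate caps the neopentyl primary and the hindered secondary hydroxyl in one operation and stops relactonisation of the γ-hydroxy amide.

Step 5
Reactants: 6 bis-silylated Weinreb amide; 7 methylmagnesium bromide
Product: 8 1-deoxy-3,4:6,7-di-O-isopropylidene-5-O-(tert-butyldimethylsilyl)-3-C-[(tert-butyldimethylsilyloxy)methyl]-D-manno-hept-2-ulose (the methyl ketone)
Conditions: MeMgBr, THF, 0 °C to rt
Reagents that add atoms: methylmagnesium bromide (7), C[Mg]Br
Why: Grignard addition to a Weinreb amide stops at the chelated tetrahedral intermediate, which should release the methyl ketone (C2=O, C3H3) on work-up without over-addition.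

Step 6
Reactants: 8 methyl ketone
Product: 10 6-deoxy-3,4-O-isopropylidene-2-O-(tert-butyldimethylsilyl)-4-C-[(tert-butyldimethylsilyloxy)methyl]-D-arabino-hexos-5-ulose (the methyl ketone aldehyde: C4 CHO; C5 OTBS; C6 and C1 in the acetonide; C7 OTBS; C2 acetyl), via terminal diol 9 (not isolated)
Conditions: H5IO6, EtOAc, rt; used crude
Reagents that add atoms: none
Why: Periodic acid hydrolyses the terminal acetonide faster than the internal tetrasubstituted dioxolane and then cleaves the 1,2-diol (Malaprade glycol cleavage) to the C4 aldehyde without touching C5.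

Step 7
Reactants: 10 methyl ketone aldehyde
Product: 12 cyclohexanone with C2 ketone and C4–OH cis to C5–OTBS and trans to C6–O (C1/C6 cis-acetonide; C7 OTBS), via lithium enolate 11 (not isolated)
Conditions: LiN(SiMe3)2 (1.05 equiv) added slowly, THF (dilute), −78 °C; AcOH, −78 °C
Reagents that add atoms: none
Why: LiN(SiMe3)2 removes a hydrogen from the C3 methyl group, the only α-position of the ketone because C1 is fully substituted, and the lithium enolate 11 adds through C3 to the C4 aldehyde to give a lithium aldolate that is protonated cold. The closest known reaction type is the intramolecular aldol addition of a methyl ketone enolate to a tethered aldehyde, as in the base-induced cyclisation of sugar-derived 6-deoxyhexos-5-uloses to 2-deoxyinososes (the ring-closing event of the Ferrier carbocyclisation). The carbocycle closes in a 6-(enolendo)-exo-trig mode, both enolate carbons C2 and C3 lying in the new ring. The new stereocentre C4 is set by a lithium-bridged chair transition state in which C7H2OTBS and the C5 and C6 oxygens are equatorial and the bridge between enolate and aldehyde oxygens holds the C4 oxygen axial, which is cis to C5–OTBS as the target requires. The step needs enolisation of the ketone in the presence of the aldehyde: the only competing acidic hydrogen is the hindered C5 methine between OTBS and the dioxolane carbon, closure from C5 onto C2 would give a four-membered ring, and the cold acidic quench forestalls retro-aldol, dehydration and β-elimination of the C6 oxygen.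

Step 8
Reactants: 12 aldol product
Product: 13 C4 triethylsilyl ether of 12
Conditions: TESOTf, 2,6-lutidine, CH2Cl2, −78 °C
Reagents that add atoms: triethylsilyl triflate, CC[Si](CC)(CC)OS(=O)(=O)C(F)(F)F
Why: Silylation of a β-hydroxy ketone with a silyl triflate and a weak hindered base at low temperature masks C4–OH without enolising or dehydrating the ketone.

Step 9
Reactants: 13 silylated ketone
Product: 15 enol triflate (C2(OTf)=C3), via lithium enolate 14 (not isolated)
Conditions: LiN(SiMe3)2, THF, −78 °C; N-(5-chloro-2-pyridyl)bis(trifluoromethanesulfonimide), −78 °C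
Reagents that add atoms: N-(5-chloro-2-pyridyl)bis(trifluoromethanesulfonimide), O=S(=O)(N(c1ccc(Cl)cn1)S(=O)(=O)C(F)(F)F)C(F)(F)F
Why: Kinetic enolate formation is possible only toward C3 because C1 is quaternary, and O-sulfonylation by the reactive pyridyl triflimide at −78 °C (enol triflate synthesis) should trap the enolate before the C4 silyloxy group can be expelled.

Step 10
Reactants: 15 enol triflate
Product: 16 cyclohexene (C2=C3) with C4 OTES, C5 OTBS, C7 OTBS and the C1/C6 acetonide
Conditions: Pd(OAc)2 (cat.), PPh3, HCO2H, Bu3N, DMF, 60 °C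
Reagents that add atoms: none
Why: Palladium-catalysed formate reduction of an enol triflate (oxidative addition to zerovalent palladium formed in the flask, formate exchange, loss of CO2, C–H reductive elimination) replaces OTf by H, and no allylic ester is yet present that could ionise.

Step 11
Reactants: 16 fully protected cyclohexene
Product: 17 diol with free C7–OH and C4–OH (C5 OTBS and acetonide kept)
Conditions: HF·pyridine, pyridine, THF, 0 °C to rt
Reagents that add atoms: none
Why: Buffered HF·pyridine desilylation follows the order TES, then primary TBS, then hindered secondary TBS, so C4–OH and C7–OH should be freed while the C5 TBS ether, flanked by two ring substituents, stays.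

Step 12
Reactants: 17 diol; 18 benzoyl chloride
Product: 19 C7,C4-dibenzoate (C5 OTBS; C1/C6 acetonide)
Conditions: BzCl (3 equiv), pyridine, DMAP (cat.), CH2Cl2, 0 °C to rt
Reagents that add atoms: benzoyl chloride (18), O=C(Cl)c1ccccc1
Why: DMAP-catalysed acylation esterifies the primary C7 and the allylic C4 hydroxyl with retention at C4, while the C1 and C6 oxygens are tied in the acetonide and C5 is silylated.

Step 13
Reactants: 19 dibenzoate
Product: 20 target CNP0217467.1
Conditions: TFA/H2O (9:1), 0 °C to rt
Reagents that add atoms: none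
Why: Acid-catalysed acetal hydrolysis and protodesilylation remove the cis-fused acetonide and the secondary TBS ether in one operation, under acidic conditions where benzoate migration between the cis C4 and C5 oxygens is slow.

**Compound list**

1 | 2,3:5,6-di-O-isopropylidene-α-D-mannofuranose | O[C@H]1O[C@H]([C@H]2COC(C)(C)O2)[C@@H]3OC(C)(C)O[C@H]13 | starting material
2 | formaldehyde | C=O | starting material
3 | 2-C-(hydroxymethyl)-2,3:5,6-di-O-isopropylidene-D-mannofuranose (anomeric mixture) | OC1O[C@H]([C@H]2COC(C)(C)O2)[C@@H]3OC(C)(C)O[C@]13CO | intermediate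
4 | 2-C-(hydroxymethyl)-2,3:5,6-di-O-isopropylidene-D-mannono-1,4-lactone | O=C1O[C@H]([C@H]2COC(C)(C)O2)[C@@H]3OC(C)(C)O[C@]13CO | intermediate
5 | 2-C-(hydroxymethyl)-2,3:5,6-di-O-isopropylidene-N-methoxy-N-methyl-D-mannonamide | CON(C)C(=O)[C@@]1(CO)OC(C)(C)O[C@H]1[C@H](O)[C@H]2COC(C)(C)O2 | intermediate
6 | 4-O-TBS-2-C-[(TBS-oxy)methyl]-2,3:5,6-di-O-isopropylidene-N-methoxy-N-methyl-D-mannonamide | CON(C)C(=O)[C@@]1(CO[Si](C)(C)C(C)(C)C)OC(C)(C)O[C@H]1[C@H](O[Si](C)(C)C(C)(C)C)[C@H]2COC(C)(C)O2 | intermediate
7 | methylmagnesium bromide | C[Mg]Br | starting material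
8 | 1-deoxy-3,4:6,7-di-O-isopropylidene-5-O-TBS-3-C-[(TBS-oxy)methyl]-D-manno-hept-2-ulose | CC(=O)[C@@]1(CO[Si](C)(C)C(C)(C)C)OC(C)(C)O[C@H]1[C@H](O[Si](C)(C)C(C)(C)C)[C@H]2COC(C)(C)O2 | intermediate
9 | 6,7-diol of 8 (not isolated) | CC(=O)[C@@]1(CO[Si](C)(C)C(C)(C)C)OC(C)(C)O[C@H]1[C@H](O[Si](C)(C)C(C)(C)C)[C@H](O)CO | intermediate
10 | 6-deoxy-3,4-O-isopropylidene-2-O-TBS-4-C-[(TBS-oxy)methyl]-D-arabino-hexos-5-ulose (methyl ketone aldehyde) | CC(=O)[C@@]1(CO[Si](C)(C)C(C)(C)C)OC(C)(C)O[C@H]1[C@H](O[Si](C)(C)C(C)(C)C)C=O | intermediate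
11 | lithium enolate of 10 (not isolated) | C=C(O[Li])[C@@]1(CO[Si](C)(C)C(C)(C)C)OC(C)(C)O[C@H]1[C@H](O[Si](C)(C)C(C)(C)C)C=O | intermediate
12 | aldol product: C2 ketone, C4–OH, C5 OTBS, C1/C6 acetonide, C7 OTBS | CC(C)(C)[Si](C)(C)OC[C@]12OC(C)(C)O[C@H]1[C@H](O[Si](C)(C)C(C)(C)C)[C@H](O)CC2=O | intermediate
13 | C4 triethylsilyl ether of 12 | CC(C)(C)[Si](C)(C)OC[C@]12OC(C)(C)O[C@H]1[C@H](O[Si](C)(C)C(C)(C)C)[C@H](O[Si](CC)(CC)CC)CC2=O | intermediate
14 | lithium enolate of 13 (not isolated) | CC(C)(C)[Si](C)(C)OC[C@]12OC(C)(C)O[C@H]1[C@H](O[Si](C)(C)C(C)(C)C)[C@H](O[Si](CC)(CC)CC)C=C2O[Li] | intermediate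
15 | enol triflate | CC(C)(C)[Si](C)(C)OC[C@]12OC(C)(C)O[C@H]1[C@H](O[Si](C)(C)C(C)(C)C)[C@H](O[Si](CC)(CC)CC)C=C2OS(=O)(=O)C(F)(F)F | intermediate
16 | protected cyclohexene (C2=C3) | CC(C)(C)[Si](C)(C)OC[C@]12OC(C)(C)O[C@H]1[C@H](O[Si](C)(C)C(C)(C)C)[C@H](O[Si](CC)(CC)CC)C=C2 | intermediate
17 | C7,C4-diol (C5 OTBS, acetonide) | OC[C@]12OC(C)(C)O[C@H]1[C@H](O[Si](C)(C)C(C)(C)C)[C@H](O)C=C2 | intermediate
18 | benzoyl chloride | O=C(Cl)c1ccccc1 | starting material
19 | C7,C4-dibenzoate (C5 OTBS, acetonide) | O=C(OC[C@]12OC(C)(C)O[C@H]1[C@H](O[Si](C)(C)C(C)(C)C)[C@H](OC(=O)c3ccccc3)C=C2)c4ccccc4 | intermediate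
20 | CNP0217467.1 | O=C(OC[C@@]1(O)C=C[C@@H](OC(=O)c2ccccc2)[C@@H](O)[C@@H]1O)c1ccccc1 | target

**Step count**

Total steps: 13. Longest linear sequence: 13 steps (1 to 20).

**Steps most likely to fail**

Step 7. The amide base may remove the C5 hydrogen of the aldehyde instead of a C3 hydrogen; the aldehyde enolate would then epimerise C5 or expel the C6 acetonide oxygen. The aldolate may also revert or dehydrate if it warms. The fallback sets out from 8 and comes back at 12. Ketone 8 is converted with LiN(SiMe3)2 and TMSCl (THF, −78 °C) into the trimethylsilyl enol ether F1, which NBS (THF, 0 °C) brominates to the bromomethyl ketone F2. Periodic acid in EtOAc then gives, through the bromo ketone diol F3, the bromo keto aldehyde F4. SmI2 (2.1 equiv, THF, −78 °C) cleaves the C–Br bond, and the trivalent samarium enolate closes onto the aldehyde through a metal-bridged transition state (intramolecular Reformatsky-type aldol) to give 12. The bromine makes C3 the only possible enolate site and no base is present.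

Step 9. The lithium enolate may expel the axial C4 silyloxy group (E1cB) before it is sulfonylated, which would form the enone and erase C4. The fallback sets out from 13 and comes back at 16. NaBH4 (MeOH, 0 °C) reduces the ketone to the C2 alcohol F5 (either epimer serves). Dehydration with bis[α,α-bis(trifluoromethyl)benzyloxy]diphenylsulfur, Ph2S[OC(CF3)2Ph]2 (CH2Cl2, rt), can remove hydrogen only from C3 because C1 carries none, so it should give the C2=C3 alkene 16 without any enolate.

Step 11. The neopentyl primary TBS ether at C7 may react too slowly relative to the C5 TBS ether, so that C5–OH is freed as well or C7 stays silylated. The fallback sets out from 16 and comes back at 20, and puts the two benzoates on one after the other. PPTS in MeOH (0 °C) removes only the triethylsilyl group to give the C4 alcohol F6. BzCl, pyridine and DMAP give the C4 benzoate F7. TFA/H2O removes both TBS ethers and the acetonide to give the tetraol 4-benzoate F8. Benzoylation of its only primary hydroxyl (BzCl 1.05 equiv, 2,4,6-collidine, CH2Cl2, −40 °C) then gives 20.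

**Further compounds**

F1 | step 7 | trimethylsilyl enol ether of 8 | C=C(O[Si](C)(C)C)[C@@]1(CO[Si](C)(C)C(C)(C)C)OC(C)(C)O[C@H]1[C@H](O[Si](C)(C)C(C)(C)C)[C@H]2COC(C)(C)O2
F2 | step 7 | bromomethyl ketone (1-bromo analogue of 8) | BrCC(=O)[C@@]1(CO[Si](C)(C)C(C)(C)C)OC(C)(C)O[C@H]1[C@H](O[Si](C)(C)C(C)(C)C)[C@H]2COC(C)(C)O2
F3 | step 7 | bromo ketone diol (bromo analogue of 9) | BrCC(=O)[C@@]1(CO[Si](C)(C)C(C)(C)C)OC(C)(C)O[C@H]1[C@H](O[Si](C)(C)C(C)(C)C)[C@H](O)CO
F4 | step 7 | bromo keto aldehyde (bromo analogue of 10) | BrCC(=O)[C@@]1(CO[Si](C)(C)C(C)(C)C)OC(C)(C)O[C@H]1[C@H](O[Si](C)(C)C(C)(C)C)C=O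
F5 | step 9 | C2 alcohol from 13 (C2 epimers) | CC(C)(C)[Si](C)(C)OC[C@]12OC(C)(C)O[C@H]1[C@H](O[Si](C)(C)C(C)(C)C)[C@H](O[Si](CC)(CC)CC)CC2O
F6 | step 11 | C4 alcohol (C5 and C7 OTBS, acetonide) | CC(C)(C)[Si](C)(C)OC[C@]12OC(C)(C)O[C@H]1[C@H](O[Si](C)(C)C(C)(C)C)[C@H](O)C=C2
F7 | step 11 | C4 benzoate (C5 and C7 OTBS, acetonide) | CC(C)(C)[Si](C)(C)OC[C@]12OC(C)(C)O[C@H]1[C@H](O[Si](C)(C)C(C)(C)C)[C@H](OC(=O)c3ccccc3)C=C2
F8 | step 11 | tetraol 4-benzoate | OC[C@@]1(O)C=C[C@@H](OC(=O)c2ccccc2)[C@@H](O)[C@@H]1O
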